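**Plan**

1. Numbering: chroman O1, C2, C3, C4, C4a, C5 to C8, C8a; side chain C1' to C8' outward from C2. The retrosynthesis cuts (a) C2'–C3' (alkyl–alkenyl coupling), (b) C3–C4 of the pyran ring, reopened as a C3=C4 alkene, and (c) the ether bond O1–C2.
2. What allows this: C2 holds CH3, O1 and two two-carbon arms, C3–C4 inside the pyran ring and C1'–C2' at the start of the chain. Drawn as vinyl groups the two arms are the same, so C2 can come from a carbinol carbon with two identical vinyl groups, one of which is later tied to C4a through an aryl vinyl group.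
3. Forward: the benzene ring is bought as 2-methylhydroquinone. Its hindered oxygen is etherified with a diethynyl carbinol, the two alkynes and an ortho-formyl group become three vinyl groups, and metathesis closes the pyran ring (the only ring made). The chain is then joined at C2'–C3', C3=C4 is saturated and the protecting groups are removed.
4. Stereochemistry: C2 (R) is the only stereocentre. It is created in the ring closure, where a chiral molybdenum alkylidene takes one of the two enantiotopic vinyl groups. Both E alkenes come from a syn-carboalumination and a stabilised Wittig reaction and pass through the coupling with retention.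

Key step: step 8

Remark on the chemistry: the phenol is carried as its triisopropylsilyl (TIPS) ether, chosen because the bulky chloride should favour the open hydroxyl in step 1 and the ether should survive the aqueous base of step 11.

Remark on the catalyst: which enantiomer of the biphenolate complex gives the (2R)-chromene cannot be derived on paper. The sense of induction in step 8 is to be established on the first run.

**Route**

Step 1
Reactants: 1 2-methylhydroquinone (2-methylbenzene-1,4-diol)
Product: 2 2-methyl-4-[(triisopropylsilyl)oxy]phenol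
Conditions: iPr3SiCl (1.0 equiv), imidazole, DMF, 0 °C
Reagents that add atoms: chlorotriisopropylsilane, CC(C)[Si](Cl)(C(C)C)C(C)C
Why: Silyl ether formation in which the bulky chloride should take the open C4 hydroxyl in preference to the C1 hydroxyl flanked by the methyl group.

Step 2
Reactants: 2 2-methyl-4-[(triisopropylsilyl)oxy]phenol
Product: 3 2-hydroxy-3-methyl-5-[(triisopropylsilyl)oxy]benzaldehyde
Conditions: MgCl2, Et3N, (CH2O)n, MeCN, reflux
Reagents that add atoms: paraformaldehyde (formaldehyde), C=O
Why: Magnesium-phenoxide-directed ortho-formylation (Casnati–Skattebøl formylation), for which only one ortho position is free and the para position is blocked.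

Step 3
Reactants: 4 ethyl acetate; 5 ethynylmagnesium bromide (0.5 M in THF, 2.3 equiv)
Product: 7 3-methylpenta-1,4-diyn-3-ol, via but-3-yn-2-one 6 (not isolated)
Conditions: THF, 0 °C to rt; then sat. aq. NH4Cl
Reagents that add atoms: none
Why: Double Grignard addition to an ester, the ynone released after the first addition being more electrophilic than the ester and taking the second alkynyl group at once.

Step 4
Reactants: 7 3-methylpenta-1,4-diyn-3-ol
Product: 8 methyl 3-methylpenta-1,4-diyn-3-yl carbonate
Conditions: n-BuLi (1.0 equiv), THF, −78 °C; ClCO2Me, −78 to 0 °C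
Reagents that add atoms: methyl chloroformate, COC(=O)Cl
Why: O-acylation of the lithium alkoxide, the hydroxyl proton being far more acidic than the alkyne protons so that one equivalent of base at low temperature deprotonates oxygen only.

Step 5
Reactants: 3 2-hydroxy-3-methyl-5-[(triisopropylsilyl)oxy]benzaldehyde; 8 methyl 3-methylpenta-1,4-diyn-3-yl carbonate
Product: 9 3-methyl-2-[(3-methylpenta-1,4-diyn-3-yl)oxy]-5-[(triisopropylsilyl)oxy]benzaldehyde
Conditions: CuCl2·2H2O (1 mol%), DBU, MeCN, −5 to 0 °C
Reagents that add atoms: none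
Why: Copper-catalysed propargylic etherification in which a copper acetylide of 8 expels methyl carbonate to give a copper allenylidene with cationic character at the tertiary carbon, a flat and slim centre that the 2,6-disubstituted phenoxide should still reach.

Step 6
Reactants: 9 3-methyl-2-[(3-methylpenta-1,4-diyn-3-yl)oxy]-5-[(triisopropylsilyl)oxy]benzaldehyde
Product: 10 3-methyl-2-[(3-methylpenta-1,4-dien-3-yl)oxy]-5-[(triisopropylsilyl)oxy]benzaldehyde
Conditions: H2 (1 atm), Pd/CaCO3 poisoned with Pb(OAc)2, quinoline, EtOAc, rt, stopped after 2 equiv H2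
Reagents that add atoms: none
Why: Lindlar semi-hydrogenation of both terminal alkynes, the usual way from aryl 1,1-disubstituted propargyl ethers to the allyl ethers, with aldehyde, arene and silyl ether inert to the poisoned catalyst.

Step 7
Reactants: 10 3-methyl-2-[(3-methylpenta-1,4-dien-3-yl)oxy]-5-[(triisopropylsilyl)oxy]benzaldehyde
Product: 11 {3-ethenyl-5-methyl-4-[(3-methylpenta-1,4-dien-3-yl)oxy]phenoxy}triisopropylsilane
Conditions: Ph3PCH3Br, KOtBu, THF, 0 °C to rt
Reagents that add atoms: methyltriphenylphosphonium bromide, C[P+](c1ccccc1)(c1ccccc1)c1ccccc1.[Br-]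
Why: Wittig methylenation of a non-enolisable aryl aldehyde; the ether carbon bears no acidic hydrogen and both ortho positions are blocked against aromatic Claisen rearrangement at this temperature.

Step 8
Reactants: 11 {3-ethenyl-5-methyl-4-[(3-methylpenta-1,4-dien-3-yl)oxy]phenoxy}triisopropylsilane
Product: 12 {[(2R)-2-ethenyl-2,8-dimethyl-2H-chromen-6-yl]oxy}triisopropylsilane
Conditions: Mo(N-2,6-iPr2C6H3)(CHCMe2Ph)[3,3'-di-tert-butyl-5,5',6,6'-tetramethylbiphenyl-2,2'-diolate] (5 mol%, using the enantiomer that gives the (2R)-chromene), C6H6, 22 °C, N2, vessel vented so that C2H4 escapes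
Reagents that add atoms: none
Why: The neophylidene first exchanges onto the unhindered styrene terminus; the resulting molybdenum benzylidene (its carbon becomes C4) adds across one of the two vinyl groups on the carbinol carbon in a [2+2] step, and cycloreversion of the metallacyclobutane forms C3=C4 and a Mo=CH2 species that carries the cycle while ethylene leaves. The closest known reaction type is the molybdenum-catalysed enantioselective ring-closing metathesis that desymmetrises achiral trienes to unsaturated cyclic tertiary ethers, together with the familiar closure of 2-vinylphenyl allyl ethers to 2H-chromenes. The pyran ring closes as a six-membered ring by ring-closing metathesis between the aryl-bound alkylidene carbon and the CH of the vinyl group, the ring alkene being cis by constraint. C2 becomes stereogenic when one vinyl group is consumed, and its configuration is set by the axially chiral biphenolate, whose tert-butyl groups and the arylimido ligand form a pocket in which methyl and aryloxy at the carbinol carbon cannot change places without steric cost. The selectivity needed is between the two enantiotopic vinyl groups only, since both give the same ring size, and the large size difference between CH3 and the 2,6-disubstituted aryloxy group secures it. The remaining vinyl group sits on a fully substituted carbon and should not enter cross-metathesis.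

Step 9
Reactants: 13 4-pentyn-1-ol
Product: 15 (E)-5-iodo-4-methylpent-4-en-1-ol, via alkenyldimethylalane 14 (not isolated)
Conditions: AlMe3 (3 equiv), Cp2ZrCl2 (0.25 equiv), CH2Cl2, 0 °C to rt; then I2, THF, −30 to 0 °C
Reagents that add atoms: trimethylaluminium, C[Al](C)C; iodine, II
Why: Zirconium-catalysed syn-carboalumination (Negishi carboalumination) puts methyl on the internal and aluminium on the terminal alkyne carbon, and iodinolysis of the C–Al bond with retention gives the E iodide.

Step 10
Reactants: 15 (E)-5-iodo-4-methylpent-4-en-1-ol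
Product: 17 ethyl (2E,6E)-7-iodo-2,6-dimethylhepta-2,6-dienoate, via (E)-5-iodo-4-methylpent-4-enal 16 (not isolated)
Conditions: TEMPO (10 mol%), PhI(OAc)2 (1.1 equiv), CH2Cl2, rt; then Ph3P=C(CH3)CO2Et, 40 °C
Reagents that add atoms: ethyl 2-(triphenylphosphoranylidene)propanoate, CCOC(=O)C(C)=P(c1ccccc1)(c1ccccc1)c1ccccc1
Why: Oxoammonium oxidation of the primary alcohol followed in the same flask by a Wittig reaction with a stabilised ylide, which should give the E enoate and leaves the alkenyl iodide untouched.

Step 11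
Reactants: 12 {[(2R)-2-ethenyl-2,8-dimethyl-2H-chromen-6-yl]oxy}triisopropylsilane; 17 ethyl (2E,6E)-7-iodo-2,6-dimethylhepta-2,6-dienoate
Product: 19 ethyl (2E,6E)-9-{(2R)-2,8-dimethyl-6-[(triisopropylsilyl)oxy]-2H-chromen-2-yl}-2,6-dimethylnona-2,6-dienoate, via B-alkyl-9-borabicyclononane 18 (not isolated)
Conditions: 9-BBN (1.3 equiv), THF, 0 °C to rt; then 17, PdCl2(dppf) (5 mol%), AsPh3, 3 M aq. K3PO4, DMF, rt
Reagents that add atoms: none
Why: 9-BBN adds in the anti-Markovnikov sense to the monosubstituted vinyl group far faster than to the 1,2-disubstituted, arene-conjugated C3=C4, and the B-alkyl Suzuki–Miyaura coupling joins C2' to C3' with retention of the E geometry while C2 is not touched.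

Step 12
Reactants: 19 ethyl (2E,6E)-9-{(2R)-2,8-dimethyl-6-[(triisopropylsilyl)oxy]-2H-chromen-2-yl}-2,6-dimethylnona-2,6-dienoate
Product: 20 ethyl (2E,6E)-9-{(2R)-2,8-dimethyl-6-[(triisopropylsilyl)oxy]-3,4-dihydro-2H-chromen-2-yl}-2,6-dimethylnona-2,6-dienoate
Conditions: TsNHNH2 (added in portions), NaOAc, DME/H2O, reflux
Reagents that add atoms: none
Why: Diimide reduction, a concerted syn transfer of H2 that is very sensitive to substitution, so the cis-disubstituted C3=C4 should be saturated well before the two trisubstituted alkenes, and no metal is present that could isomerise them.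

Step 13
Reactants: 20 ethyl (2E,6E)-9-{(2R)-2,8-dimethyl-6-[(triisopropylsilyl)oxy]-3,4-dihydro-2H-chromen-2-yl}-2,6-dimethylnona-2,6-dienoate
Product: 21 ethyl (2E,6E)-9-[(2R)-6-hydroxy-2,8-dimethyl-3,4-dihydro-2H-chromen-2-yl]-2,6-dimethylnona-2,6-dienoate
Conditions: Bu4NF (1.1 equiv), AcOH (1.1 equiv), THF, 0 °C
Reagents that add atoms: none
Why: Fluoride cleavage of the aryl silyl ether driven by Si–F bond formation, buffered with acetic acid so that the ester and the alkenes are left alone.

Step 14
Reactants: 21 ethyl (2E,6E)-9-[(2R)-6-hydroxy-2,8-dimethyl-3,4-dihydro-2H-chromen-2-yl]-2,6-dimethylnona-2,6-dienoate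
Product: 22 (2E,6E)-9-[(2R)-6-hydroxy-2,8-dimethyl-3,4-dihydro-2H-chromen-2-yl]-2,6-dimethylnona-2,6-dienoic acid (CNP0176653.1)
Conditions: LiOH·H2O (5 equiv), THF/MeOH/H2O, 40 °C, degassed, Ar; then 1 M HCl to pH 3
Reagents that add atoms: lithium hydroxide, [Li+].[OH-]
Why: Saponification of the conjugated ethyl ester; C2 is quaternary and cannot epimerise, the E enoate is the stable isomer, and exclusion of air protects the electron-rich 6-hydroxychroman in base.

**Compound list**

1 | 2-methylhydroquinone | Cc1cc(O)ccc1O | starting material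
2 | 2-methyl-4-[(triisopropylsilyl)oxy]phenol | Cc1cc(O[Si](C(C)C)(C(C)C)C(C)C)ccc1O | intermediate
3 | 2-hydroxy-3-methyl-5-[(triisopropylsilyl)oxy]benzaldehyde | Cc1cc(O[Si](C(C)C)(C(C)C)C(C)C)cc(C=O)c1O | intermediate
4 | ethyl acetate | CCOC(C)=O | starting material
5 | ethynylmagnesium bromide | C#C[Mg]Br | starting material
6 | but-3-yn-2-one | CC(=O)C#C | intermediate (not isolated)
7 | 3-methylpenta-1,4-diyn-3-ol | C#CC(C)(O)C#C | intermediate
8 | methyl 3-methylpenta-1,4-diyn-3-yl carbonate | COC(=O)OC(C)(C#C)C#C | intermediate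
9 | 3-methyl-2-[(3-methylpenta-1,4-diyn-3-yl)oxy]-5-[(triisopropylsilyl)oxy]benzaldehyde | C#CC(C)(C#C)Oc1c(C)cc(O[Si](C(C)C)(C(C)C)C(C)C)cc1C=O | intermediate
10 | 3-methyl-2-[(3-methylpenta-1,4-dien-3-yl)oxy]-5-[(triisopropylsilyl)oxy]benzaldehyde | C=CC(C)(C=C)Oc1c(C)cc(O[Si](C(C)C)(C(C)C)C(C)C)cc1C=O | intermediate
11 | {3-ethenyl-5-methyl-4-[(3-methylpenta-1,4-dien-3-yl)oxy]phenoxy}triisopropylsilane | C=CC(C)(C=C)Oc1c(C)cc(O[Si](C(C)C)(C(C)C)C(C)C)cc1C=C | intermediate (key-step precursor)
12 | {[(2R)-2-ethenyl-2,8-dimethyl-2H-chromen-6-yl]oxy}triisopropylsilane | C=C[C@]1(C)C=Cc2cc(O[Si](C(C)C)(C(C)C)C(C)C)cc(C)c2O1 | intermediate (key-step product)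
13 | 4-pentyn-1-ol | C#CCCCO | starting material
14 | dimethylaluminium (E)-5-(dimethylalumanyl)-4-methylpent-4-en-1-olate | C[Al](C)/C=C(\C)CCCO[Al](C)C | intermediate (not isolated)
15 | (E)-5-iodo-4-methylpent-4-en-1-ol | C/C(=C\I)CCCO | intermediate
16 | (E)-5-iodo-4-methylpent-4-enal | C/C(=C\I)CCC=O | intermediate (not isolated)
17 | ethyl (2E,6E)-7-iodo-2,6-dimethylhepta-2,6-dienoate | CCOC(=O)/C(C)=C/CC/C(C)=C/I | intermediate
18 | 9-(2-{(2R)-2,8-dimethyl-6-[(triisopropylsilyl)oxy]-2H-chromen-2-yl}ethyl)-9-borabicyclo[3.3.1]nonane | C[C@@]1(CCB2C3CCCC2CCC3)C=Cc2cc(O[Si](C(C)C)(C(C)C)C(C)C)cc(C)c2O1 | intermediate (not isolated)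
19 | ethyl (2E,6E)-9-{(2R)-2,8-dimethyl-6-[(triisopropylsilyl)oxy]-2H-chromen-2-yl}-2,6-dimethylnona-2,6-dienoate | CCOC(=O)/C(C)=C/CC/C(C)=C/CC[C@]1(C)C=Cc2cc(O[Si](C(C)C)(C(C)C)C(C)C)cc(C)c2O1 | intermediate
20 | ethyl (2E,6E)-9-{(2R)-2,8-dimethyl-6-[(triisopropylsilyl)oxy]-3,4-dihydro-2H-chromen-2-yl}-2,6-dimethylnona-2,6-dienoate | CCOC(=O)/C(C)=C/CC/C(C)=C/CC[C@]1(C)CCc2cc(O[Si](C(C)C)(C(C)C)C(C)C)cc(C)c2O1 | intermediate
21 | ethyl (2E,6E)-9-[(2R)-6-hydroxy-2,8-dimethyl-3,4-dihydro-2H-chromen-2-yl]-2,6-dimethylnona-2,6-dienoate | CCOC(=O)/C(C)=C/CC/C(C)=C/CC[C@]1(C)CCc2cc(O)cc(C)c2O1 | intermediate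
22 | (2E,6E)-9-[(2R)-6-hydroxy-2,8-dimethyl-3,4-dihydro-2H-chromen-2-yl]-2,6-dimethylnona-2,6-dienoic acid | C/C(=C\CC[C@]1(C)CCc2cc(O)cc(C)c2O1)CC/C=C(\C)C(=O)O | target

**Count and risks**

Total: 14 steps. Longest linear sequence: 10 steps (1, 2, 5, 6, 7, 8, 11, 12, 13, 14).

Step 8. The catalyst may discriminate poorly between the two enantiotopic vinyl groups, because the twisted 2,6-disubstituted aryl ether presents them differently from the alkyl ethers of the precedent. Turnover may also be slow, because the benzylidene has to reach a vinyl group on a fully substituted carbon. The fallback sets out from 3 and returns at 12, with C2 set in the ether-forming step instead. Phenol 3 opens 2-methyl-2-vinyloxirane under Pd2(dba)3·CHCl3 and the enantiomer of N,N'-(cyclohexane-1,2-diyl)bis[2-(diphenylphosphanyl)benzamide] that favours the S ether (CH2Cl2, rt). This is an asymmetric allylic etherification through an equilibrating π-allylpalladium complex that delivers the phenoxide to the tertiary terminus, and it should give 2-{[(2S)-1-hydroxy-2-methylbut-3-en-2-yl]oxy}-3-methyl-5-[(triisopropylsilyl)oxy]benzaldehyde F1. Wittig methylenation of the aryl aldehyde (Ph3PCH3Br, KOtBu in excess) gives (2S)-2-{2-ethenyl-6-methyl-4-[(triisopropylsilyl)oxy]phenoxy}-2-methylbut-3-en-1-ol F2. Ring-closing metathesis with the achiral complex RuCl2(H2IMes)(=CH-C6H4-2-OiPr) (H2IMes = 1,3-dimesitylimidazolidin-2-ylidene; CH2Cl2, 40 °C) closes the same C3=C4 bond to give {(2S)-2,8-dimethyl-6-[(triisopropylsilyl)oxy]-2H-chromen-2-yl}methanol F3. Dess–Martin oxidation gives (2S)-2,8-dimethyl-6-[(triisopropylsilyl)oxy]-2H-chromene-2-carbaldehyde F4, and a second Wittig methylenation returns to 12.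

Step 5. Capture of the copper allenylidene by the hindered, hydrogen-bonded phenoxide may be slow, so that copper-mediated self-reaction of the diyne electrophile overtakes ether formation. The fallback sets out from 3 and returns at 11, and it makes steps 3, 4 and 6 unnecessary. Pd(PPh3)4-catalysed opening of 2-methyl-2-vinyloxirane by 3 (THF, rt; attack at the tertiary terminus of the π-allyl complex) gives racemic 2-[(1-hydroxy-2-methylbut-3-en-2-yl)oxy]-3-methyl-5-[(triisopropylsilyl)oxy]benzaldehyde F5. Dess–Martin oxidation gives racemic 2-{2-formyl-6-methyl-4-[(triisopropylsilyl)oxy]phenoxy}-2-methylbut-3-enal F6. Double Wittig methylenation (Ph3PCH3Br, KOtBu) makes the two aliphatic arms identical again and gives 11.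

Step 12. Chemoselectivity of the diimide transfer may be lost, with partial saturation of C3'=C4' or of the enoate, or conversion of the hindered C3=C4 may stay incomplete. The fallback sets out from 12 and returns at 20, saturating C3=C4 while it is the only alkene in the molecule. Hydroboration of 12 with 9-BBN as in step 11, then NaOH/H2O2, gives 2-{(2R)-2,8-dimethyl-6-[(triisopropylsilyl)oxy]-2H-chromen-2-yl}ethan-1-ol F7. Hydrogenation (H2, Pd/C, EtOAc) gives 2-{(2S)-2,8-dimethyl-6-[(triisopropylsilyl)oxy]-3,4-dihydro-2H-chromen-2-yl}ethan-1-ol F8, where the descriptor changes by priority only. I2, PPh3 and imidazole give {[(2S)-2-(2-iodoethyl)-2,8-dimethyl-3,4-dihydro-2H-chromen-6-yl]oxy}triisopropylsilane F9. Lithium–iodine exchange (t-BuLi, 2 equiv, Et2O, −78 °C) and trapping with 9-methoxy-9-borabicyclo[3.3.1]nonane give lithium 9-(2-{(2R)-2,8-dimethyl-6-[(triisopropylsilyl)oxy]-3,4-dihydro-2H-chromen-2-yl}ethyl)-9-methoxy-9-boranuidabicyclo[3.3.1]nonane F10. This is coupled in the same flask with 17 (PdCl2(dppf), aq. K3PO4, DMF, rt) to reach 20.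

**Further compounds**

F1 | step 8 | 2-{[(2S)-1-hydroxy-2-methylbut-3-en-2-yl]oxy}-3-methyl-5-[(triisopropylsilyl)oxy]benzaldehyde | OC[C@](C)(C=C)Oc1c(C)cc(O[Si](C(C)C)(C(C)C)C(C)C)cc1C=O
F2 | step 8 | (2S)-2-{2-ethenyl-6-methyl-4-[(triisopropylsilyl)oxy]phenoxy}-2-methylbut-3-en-1-ol | OC[C@](C)(C=C)Oc1c(C)cc(O[Si](C(C)C)(C(C)C)C(C)C)cc1C=C
F3 | step 8 | {(2S)-2,8-dimethyl-6-[(triisopropylsilyl)oxy]-2H-chromen-2-yl}methanol | OC[C@]1(C)C=Cc2cc(O[Si](C(C)C)(C(C)C)C(C)C)cc(C)c2O1
F4 | step 8 | (2S)-2,8-dimethyl-6-[(triisopropylsilyl)oxy]-2H-chromene-2-carbaldehyde | O=C[C@]1(C)C=Cc2cc(O[Si](C(C)C)(C(C)C)C(C)C)cc(C)c2O1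
F5 | step 5 | racemic 2-[(1-hydroxy-2-methylbut-3-en-2-yl)oxy]-3-methyl-5-[(triisopropylsilyl)oxy]benzaldehyde | OCC(C)(C=C)Oc1c(C)cc(O[Si](C(C)C)(C(C)C)C(C)C)cc1C=O
F6 | step 5 | racemic 2-{2-formyl-6-methyl-4-[(triisopropylsilyl)oxy]phenoxy}-2-methylbut-3-enal | O=CC(C)(C=C)Oc1c(C)cc(O[Si](C(C)C)(C(C)C)C(C)C)cc1C=O
F7 | step 12 | 2-{(2R)-2,8-dimethyl-6-[(triisopropylsilyl)oxy]-2H-chromen-2-yl}ethan-1-ol | OCC[C@]1(C)C=Cc2cc(O[Si](C(C)C)(C(C)C)C(C)C)cc(C)c2O1
F8 | step 12 | 2-{(2S)-2,8-dimethyl-6-[(triisopropylsilyl)oxy]-3,4-dihydro-2H-chromen-2-yl}ethan-1-ol | OCC[C@]1(C)CCc2cc(O[Si](C(C)C)(C(C)C)C(C)C)cc(C)c2O1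
F9 | step 12 | {[(2S)-2-(2-iodoethyl)-2,8-dimethyl-3,4-dihydro-2H-chromen-6-yl]oxy}triisopropylsilane | ICC[C@]1(C)CCc2cc(O[Si](C(C)C)(C(C)C)C(C)C)cc(C)c2O1
F10 | step 12 | lithium 9-(2-{(2R)-2,8-dimethyl-6-[(triisopropylsilyl)oxy]-3,4-dihydro-2H-chromen-2-yl}ethyl)-9-methoxy-9-boranuidabicyclo[3.3.1]nonane | [Li+].CO[B-]1(CC[C@]4(C)CCc5cc(O[Si](C(C)C)(C(C)C)C(C)C)cc(C)c5O4)C2CCCC1CCC2
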